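- The dusk run showed me a habit worth counting: each exchange uses one incoming ligand and frees one leaving ligand, so a reading of complex with one exchanged also tells how far both ligands have moved.

| flask | starting complex | incoming ligand | leaving ligand | temperature | remark | time |
|---|---|---|---|---|---|---|
| summer | 0.090 M | 0.072 M | 0.45 M | 25 °C | the very flask that is asked about, followed so far |  |
| dusk | 0.045 M | 0.072 M | 0.45 M | 20 °C | run made earlier |  |
| flask | 0.090 M | 0.0720 M | 0.450 M | 25 °C |  | 2.0 h |

| run | time / min | complex with one exchanged / % | starting complex / % |
|---|---|---|---|
| summer | 20.0 | 16.6 | 81.1 |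
| summer | 40.0 | 20.3 | 77.7 |
| summer | 60.0 | 21.0 | 77.8 |
| summer | 80.0 | 18.8 | 77.6 |
| summer | 90.0 | 19.3 | 78.3 |
| summer | 120 | 18.0 | 79.3 |
| dusk | 20.0 | 13.4 | 85.2 |
| dusk | 40.0 | 18.5 | 79.3 |
| dusk | 60.0 | 20.0 | 76.0 |
| dusk | 80.0 | 19.9 | 73.2 |
| dusk | 90.0 | 20.7 | 75.2 |
| dusk | 120 | 20.2 | 75.7 |

(each reading ± 0.5 percentage points)

- ochre: change nothing and wait 40 min more
- red: at 2.0 h raise the temperature by 20 K, then wait 40 min
- teal: at 2.0 h add incoming ligand, 50.0% of the amount charged, then wait 40 min
- violet: at 2.0 h take out 90% of the leaving ligand then present, then wait 40 min

- additions bring no volume worth counting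

* complex with one exchanged, in percent of the starting complex first charged, at 2.0 h
* which option adds most complex with one exchanged ("none" when 2 percentage points or less is all one gets) (ochre / red / teal / violet / none)
* complex with one exchanged present, in percent of the starting complex first charged, after ochre
* complex with one exchanged present, in percent of the starting complex first charged, after red

- In the summer flask less incoming ligand was charged than starting complex, which makes it the limiting reagent, so the turnovers matter to its balance.
- I named the turnover quotient: the ratio of complex with one exchanged to starting complex, times counted leaving ligand, divided by counted incoming ligand. Dusk's last reading gave 1.95.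
- My first way to the summer flask at 2.0 h used its own readings: the last three average 18.7%.
- My second way used dusk alone. I took dusk's final share as a first guess for the count, which gave a ratio of 0.224 and so 18.3%, counting those two forms as the whole.
- The two ways differ by less than the scatter, although dusk ran cooler, so I trusted that level.
- They part earlier. Summer's quotient read 2.38 at 60.0 min and 1.90 at 120 min. A true constant doesn't sink like that, so the count was the cheat, and I kept the quotient as a late working number.
- The forecast gave 18.6%, 17.6% after ochre, 21% after red and chose violet: “Violet is best.”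

- The summer flask held 18.3% at 2.0 h; ochre left 17.8%, red gave 27.2%, and red added most, 8.9 percentage points. Free incoming ligand stood at 38.9%, while my count said 77.1%. Putting the free amount into the quotient gave 3.91, twice the counted value, beside 3.8 in the first line below.

    starting complex + incoming ligand ⇌ leaving ligand + complex with one exchanged (K = 3.80, k = 0.00440 /M/s, Ea = 68.0 kJ/mol, ΔH = 18.0 kJ/mol)
    complex with one exchanged + incoming ligand ⇌ leaving ligand + complex with two exchanged (K = 1.40, k = 0.0120 /M/s, Ea = 61.0 kJ/mol, ΔH = −46.0 kJ/mol)
    complex with two exchanged + incoming ligand ⇌ leaving ligand + complex with three exchanged (K = 14.0, k = 0.00390 /M/s, Ea = 75.0 kJ/mol, ΔH = −49.0 kJ/mol)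
    complex with three exchanged + incoming ligand ⇌ leaving ligand + complex with four exchanged (K = 2.40, k = 0.00670 /M/s, Ea = 72.0 kJ/mol, ΔH = −46.0 kJ/mol)
    incoming ligand ⇌ dormant form (K = 0.880, k = 1.80 × 10⁻⁴ /s, Ea = 82.0 kJ/mol, ΔH = −21.0 kJ/mol)
    (constants at 25 °C)

- For the neighbour with 0.029 M of incoming ligand, I scaled dusk's final share, my first guess, to its charge and kept the quotient, which gave a ratio of 0.0923 and so 8.45%. That flask gave 8.84%.

The earlier runs and the new flask stem from a simulated flask with made-up constants.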